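A one-step world has one unknown: what is not product is substrate. These flasks hide two forms, substrate and intermediate, while the readings show target and homo product.

| flask | substrate | partner | remark | time |
|---|---|---|---|---|
| north-west | 0.042 M | 0.0504 M | run made earlier |  |
| north-east | 0.021 M | 0.0504 M | run made earlier |  |
| south-west | 0.084 M | 0.0504 M | run made earlier |  |
| east | 0.042 M | 0.025 M | run made earlier |  |
| teal | 0.042 M (fed, over 50 h) | 0.0504 M | all else is in the flask from the start; the feed brings no volume worth counting | 2.5 d |
| red | 0.042 M | 0.0504 M | everything together at the start | 2.5 d |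
| green | 0.042 M | 0.0504 M (fed, over 50 h) | all else is in the flask from the start; the feed brings no volume worth counting | 2.5 d |

north-west run (percent of the substrate charged)

| time / h | homo product / % | target / % |
|---|---|---|
| 3.00 | 0.5 | 1.4 |
| 10.0 | 1.2 | 5.8 |
| 15.0 | 4.3 | 7.8 |
| 25.0 | 14.0 | 10.3 |
| 40.0 | 29.0 | 10.2 |

north-east run (percent of the substrate charged)

| time / d | homo product / % | target / % |
|---|---|---|
| 0.250 | 0 | 4.0 |
| 0.417 | 1.4 | 6.7 |
| 0.833 | 3.9 | 10.6 |
| 1.67 | 19.7 | 12.5 |
| 3.00 | 44.5 | 11.4 |

south-west run (percent of the substrate charged)

| time / d | homo product / % | target / % |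
|---|---|---|
| 0.250 | 1.2 | 4.4 |
| 0.833 | 14.5 | 8.2 |
| 1.25 | 28.0 | 7.7 |
| 2.00 | 49.8 | 6.3 |
| 3.00 | 66.9 | 4.9 |

east run (percent of the substrate charged)

| time / d | homo product / % | target / % |
|---|---|---|
| 0.625 | 6.4 | 5.0 |
| 1.25 | 21.8 | 6.0 |
| 1.67 | 34.3 | 4.8 |
| 2.50 | 53.6 | 4.0 |
| 3.00 | 62.3 | 3.7 |

(each reading ± 0.5 percentage points)

- in percentages every species weighs as the substrate in it: one homo product counts as two
- steps thought possible: substrate -> intermediate; partner + intermediate <-> target; 2 intermediate -> homo product

- which flask leads in amount of homo product, in percent of the substrate charged ("all alike" within 1.5 percentage points) (teal / red / green / all alike)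
- how much homo product is there at the end, in percent of the substrate charged: teal
- how much homo product is there at the end, in percent of the substrate charged: red
- how much homo product is there at the end, in percent of the substrate charged: green

For the bench: in teal, red and green substrate is the limiting reagent, 0.042 M against 0.0504 M of partner, so its balance is the one to keep. The east run at 2.50 d gives 42.4% for the unread remainder, the charge minus homo product and target. Halving the partner left it in place within the scatter at the one time the two runs share: north-west holds 60.8% at 40.0 h, east 60.9% at 1.67 d. The substrate charge moved it: at 3.00 d, north-east keeps 44.1%, more than the 28.2% of south-west. So the substrate charge is what not to touch. Red, taking that remainder and the last north-west target of 10.2%, should show homo product near 47.4% on this note's reckoning.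

The forecast stands lower for red, at 46.5%, with 23% for teal and 49.5% for green, which it puts first: “Green starts with little partner”.

The flasks end with 22.4% in teal, 49.0% in red and 50.6% in green, so green leads.

    substrate → intermediate (k = 0.0293 h⁻¹)
    partner + intermediate ⇌ target (K = 7.51 M⁻¹, k = 8.59 M⁻¹ h⁻¹)
    2 intermediate → homo product (k = 1.54 M⁻¹ h⁻¹)

Red ends with a remainder of 42.2%, against 42.4% in east, and it stands as 17.2% substrate and 24.9% intermediate. Green's remainder is 41.0%. A neighbour of green charged with 0.011 M of substrate, a quarter of the recipe, keeps 58.4%, more than green. Its substrate stands at 17.2%, as in green, and its homo product reaches 26.5%, while intermediate holds 41.2%.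

Readings and results were generated by integration on assumed constants, and the scatter is random.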